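The numbers in the tables were generated by integration on assumed constants; the scatter is artificial.

Z is conserved: each mole charged stands as solid, as J, or as forms I do not read. Q is held at 3.3 mM, so Z is the limiting reagent, and I write its balance.

| setting | gamma | beta | teal | red | amber | blue | violet |
|---|---|---|---|---|---|---|---|
| Z | 6.8 × 10⁻⁴ M | 0.041 M | 8.0 × 10⁻⁴ M | 0.0020 M | 0.0060 M | 0.020 M | 0.060 M |
| Q | 3.3 mM (held) | 3.3 mM (held) | 3.3 mM (held) | 3.3 mM (held) | 3.3 mM (held) | 3.3 mM (held) | 3.3 mM (held) |
| remark | run made earlier | run made earlier |  |  |  |  |  |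
| time |  |  | 1.0 h | 1.0 h | 1.0 h | 1.0 h | 1.0 h |

| run | time / min | J / % | Z / % |
|---|---|---|---|
| gamma | 8.00 | 3 | 1 |
| gamma | 15.0 | 8 | 0 |
| gamma | 25.0 | 19 | 0 |
| gamma | 30.0 | 25 | 1 |
| gamma | 40.0 | 35 | 0 |
| beta | 8.00 | 0 | 79 |
| beta | 15.0 | 1 | 67 |
| beta | 25.0 | 2 | 46 |
| beta | 30.0 | 5 | 39 |
| beta | 40.0 | 7 | 20 |

(scatter of a reading: 1.5 percentage points)

- Z is a solid; its amount is given per volume of the solution
- at the start none of Q is in solution
- at the start none of Z is in solution
- "hardly changes" means that all values lie within two and a half points (for a concentration: within two and a half percent of the largest)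

- [J] at the end for teal, red, amber, blue, violet, in this order
- the shape of the row from first to last (hardly changes / rises, then falls / falls, then rises / rises all the way / falls all the way)

I read the beta table row by row. From the first row to the second, solid Z falls at 7.03 × 10⁻⁴ M min⁻¹. From the fourth row to the last, it falls at 7.79 × 10⁻⁴ M min⁻¹. The fall looks straight, a zero-order supply. Between the first and last rows the solid loses 7.56 × 10⁻⁴ M min⁻¹. I call this reading the feed, the rate at which solid Z enters solution while solid stands. With Q at 3.3 mM, a charge divided by the feed is its estimated clearing time.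

Gamma's clearing time is 0.900 min, shorter than the time of its first reading, 8.00 min. So I read gamma as the chain to J with supply out of the way. At 40.0 min it reads J 35%, more than the 7% of beta. The balance leaves 65.0% of gamma unread.

Teal, red and amber have clearing times of 1.06 min, 2.65 min and 7.94 min, much shorter than 1.0 h. So I let them follow gamma. Its slope from the third row to the last, carried to 1.0 h, gives 56.3% of the charge: 4.51 × 10⁻⁴ M, 0.00113 M, 0.00338 M.

Blue's clearing time is 26.5 min. That leaves 33.5 min of the hour. Gamma reads 25% at 30.0 min, so I take 0.00500 M for blue. Violet's clearing time is 79.4 min, longer than 1.0 h. By the feed, violet's solid at 1.0 h stands at 24.4%, and beta's last row reads 20%. I carry beta's J share in that row over to violet, which gives 0.00420 M. My row falls after blue.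

The forecast gives 4.400 × 10⁻⁴ M, 0.00105 M, 0.0029 M, 0.0075 M, 0.0062 M: rises, then falls. It stands higher than mine at blue and violet. Of violet it says: “solid Z persists all hour, so J stays starved”.

The flasks give 3.99 × 10⁻⁴ M, 9.81 × 10⁻⁴ M, 0.00275 M, 0.00660 M, 0.00550 M: rises, then falls. The forecast stands within the margin, and its shape is right.

    E + G → D (k = 1.80 L mol⁻¹ s⁻¹)
    G + D → X (k = 1.30 L mol⁻¹ s⁻¹)
    G + X → J (k = 0.0680 L mol⁻¹ s⁻¹)
    Q ⇌ G, rate k4*(csat - [G]) (kL = 0.0150 s⁻¹)
    Z ⇌ E, rate k5*(cs5 - [E]) while solid is left; crystals form when [E] > cs5 (solubility = 11.0 mM, k = 0.00190 s⁻¹)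

Violet's clearing time of 79.4 min is longer than 1.00 h, and at that time violet holds Z 20.4%, against the 24.4% from the feed. Blue's clearing time of 26.5 min is shorter than 0.500 h, and at that time blue holds Z 0%.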